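**Plan**
- Late cuts: in each flavone unit the O1–C2 bond, the C2–C3 (aldol) bond and the C4–C4a acyl bond, leading back to a 4,4'-dimethoxybiphenyl-2,2',6,6'-tetraol whose two rings are told apart by benzyl ethers and bromine blocking atoms.
- Central cut: the 8,8'' axis is left intact; ring A of the acacetin half is opened at C8–C8a, giving a 6-(arylmethyl)-4-methoxy-2-pyranone. This goes back to an arylacetic acid plus methyl acetoacetate, and the acid to 2,4,6-trihydroxybenzaldehyde by one-carbon homologation.
- Forward order: ring A of the apigenin half is bought as the aldehyde and receives methyl, benzyl and two bromine groups; the side chain is built and closed to the 2-pyranone; the pyranone is recyclised to ring A of the acacetin half, which creates the axis; the acacetin pyranone ring follows; hydrogenolysis; the apigenin pyranone ring; BCl3 unmasking.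
- Stereochemistry: the target has no stereocentre; the E-enones arise from aldol dehydration and disappear on cyclisation; the hindered axis is formed without control.

Key step: step 9

Assumption: the target SMILES carries no axial descriptor, so the 8,8'' axis (stereogenic from compound 21 onward) is made as the racemate.

**Step 1**
Reactants: 1 2,4,6-trihydroxybenzaldehyde
Product: 2 2,6-dihydroxy-4-methoxybenzaldehyde
Conditions: Me2SO4 (1.0 equiv), K2CO3 (1.0 equiv), acetone, 0 °C to rt
Reagents that add atoms: dimethyl sulfate, COS(=O)(=O)OC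
Why: Williamson O-methylation with one equivalent of a hard electrophile should take place at the 4-hydroxyl, which is para to the formyl group, the most acidic, and the only one free of both the hydrogen bond to and the steric shielding by the aldehyde.

**Step 2**
Reactants: 2 2,6-dihydroxy-4-methoxybenzaldehyde
Product: 3 2,6-bis(benzyloxy)-4-methoxybenzaldehyde
Conditions: BnBr (2.4 equiv), K2CO3, DMF, 60 °C
Reagents that add atoms: benzyl bromide, BrCc1ccccc1
Why: Williamson etherification under forcing conditions alkylates both remaining hydroxyls, including the hydrogen-bonded one, as is routine for phloroglucinaldehyde ethers.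

**Step 3**
Reactants: 3 2,6-bis(benzyloxy)-4-methoxybenzaldehyde
Product: 4 2,6-bis(benzyloxy)-3,5-dibromo-4-methoxybenzaldehyde
Conditions: NBS (2.2 equiv), DMF, 0 °C to rt, dark
Reagents that add atoms: N-bromosuccinimide, O=C1CCC(=O)N1Br
Why: Electrophilic aromatic bromination should fill the only two open positions, each ortho/para to three alkoxy groups and meta to the formyl group, and the two bromines later keep every electrophile off this ring until they are removed together with the benzyl groups.

**Step 4**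
Reactants: 4 2,6-bis(benzyloxy)-3,5-dibromo-4-methoxybenzaldehyde
Product: 5 1,3-bis(benzyloxy)-4,6-dibromo-5-methoxy-2-(2-methoxyethenyl)benzene (E/Z mixture)
Conditions: Ph3P(CH2OMe)Cl, KOtBu, THF, 0 °C to rt
Reagents that add atoms: (methoxymethyl)triphenylphosphonium chloride, COC[P+](c1ccccc1)(c1ccccc1)c1ccccc1.[Cl-]
Why: Wittig methoxymethylenation of a non-enolisable aryl aldehyde adds the one carbon of the future acetic acid chain, and both alkene isomers converge in the next step.

**Step 5**
Reactants: 5 1,3-bis(benzyloxy)-4,6-dibromo-5-methoxy-2-(2-methoxyethenyl)benzene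
Product: 7 [2,6-bis(benzyloxy)-3,5-dibromo-4-methoxyphenyl]acetic acid, via arylacetaldehyde 6 (not isolated)
Conditions: 2 M HCl, THF, 45 °C; then NaH2PO4 buffer (pH 4), t-BuOH, 2-methyl-2-butene, NaClO2, rt
Reagents that add atoms: water, O; sodium chlorite, [Na+].[O-]Cl=O
Why: Acid hydrolysis of the enol ether followed by Pinnick oxidation of the crude aldehyde should give the acid cleanly, because the fully substituted ring cannot be chlorinated by the hypochlorite by-product, which the alkene scavenges.

**Step 6**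
Reactants: 7 [2,6-bis(benzyloxy)-3,5-dibromo-4-methoxyphenyl]acetic acid; 8 methyl acetoacetate
Product: 10 methyl 6-[2,6-bis(benzyloxy)-3,5-dibromo-4-methoxyphenyl]-3,5-dioxohexanoate, via acyl imidazolide 9 (not isolated)
Conditions: 7, CDI, THF, rt; added at −78 °C to the dianion of 8 (3 equiv; NaH then n-BuLi, THF, 0 °C), then 0 °C; 1 M HCl
Reagents that add atoms: 1,1'-carbonyldiimidazole, O=C(n1ccnc1)n1ccnc1 (its imidazole ring is carried only by intermediate 9)
Why: Huckin–Weiler γ-acylation, in which the terminal carbanion of the acetoacetate dianion attacks the N-acylimidazole, excess dianion absorbs the acidic product, and the butyllithium is consumed before the aryl bromide is present.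

**Step 7**
Reactants: 10 methyl 6-[2,6-bis(benzyloxy)-3,5-dibromo-4-methoxyphenyl]-3,5-dioxohexanoate
Product: 11 6-[2,6-bis(benzyloxy)-3,5-dibromo-4-methoxybenzyl]-4-hydroxy-2H-pyran-2-one
Conditions: DBU (1.5 equiv), toluene, 80 °C; then 1 M HCl
Reagents that add atoms: none
Why: DBU-promoted enol lactonisation of a 3,5-dioxo ester (the C5 enol oxygen attacks the ester, methanol leaves) is the standard entry to 6-substituted 4-hydroxy-2-pyranones.

**Step 8**
Reactants: 11 6-[2,6-bis(benzyloxy)-3,5-dibromo-4-methoxybenzyl]-4-hydroxy-2H-pyran-2-one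
Product: 12 6-[2,6-bis(benzyloxy)-3,5-dibromo-4-methoxybenzyl]-4-methoxy-2H-pyran-2-one
Conditions: Me2SO4 (1.2 equiv), K2CO3, acetone, reflux
Reagents that add atoms: dimethyl sulfate, COS(=O)(=O)OC
Why: O-alkylation of the vinylogous acid with Me2SO4/K2CO3 in acetone is known to favour the 4-methoxy-2-pyranone over the isomeric 2-methoxy-4-pyranone.

**Step 9**
Reactants: 12 6-[2,6-bis(benzyloxy)-3,5-dibromo-4-methoxybenzyl]-4-methoxy-2H-pyran-2-one
Product: 14 2',6'-bis(benzyloxy)-3',5'-dibromo-4,4'-dimethoxybiphenyl-2,6-diol, via ring-opened enoate ester 13 (not isolated)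
Conditions: NaOMe (5 equiv), MeOH, reflux, Ar; then 1 M HCl
Reagents that add atoms: sodium methoxide, C[O-].[Na+] (its methoxy group is held only by intermediate 13 and leaves again as methanol)
Why: Methoxide adds to the lactone carbonyl and opens the ring to the (2E)-3-methoxy-5-oxo ester 13, whose double-bond geometry, fixed by the former ring, keeps the ester beside the benzyl ketone chain; the ketone enolate carbon that bears the aryl group then attacks the ester carbon, methoxide leaves, and the cyclohexenedione tautomerises to the resorcinol, so the C8–C8a bond, ring A of the acacetin half and the biaryl axis arise without any aryl–aryl coupling. The closest known reaction is the base-induced conversion of 6-alkyl-4-methoxy-2-pyranones into 5-methoxyresorcinols, a Dieckmann-type Claisen condensation. The ring closes in a 6-(enolexo)-exo-trig mode. No stereocentre is formed, and the axis becomes stereogenic only later and is then racemic. The step needs closure through carbon and not back through oxygen: oxygen closure only regenerates 12, the methyl enol ether keeps the 4-oxygen out of play and the ester electrophilic, and carbon closure alone is made irreversible by aromatisation to the phenoxide, while the aryl group and its two bromines acidify the attacking CH2. The methyl ether that survives lies para to the axis and later forces pyranone closure through an oxygen ortho to the axis.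

**Step 10**
Reactants: 14 2',6'-bis(benzyloxy)-3',5'-dibromo-4,4'-dimethoxybiphenyl-2,6-diol
Product: 16 1-[2',6'-bis(benzyloxy)-3',5'-dibromo-2,6-dihydroxy-4,4'-dimethoxybiphenyl-3-yl]ethanone, via ketiminium chloride 15 (not isolated)
Conditions: MeCN, ZnCl2, HCl (g), Et2O, 0 °C; then H2O, reflux
Reagents that add atoms: acetonitrile, CC#N; water, O; hydrogen chloride, Cl (chloride only in intermediate 15)
Why: Houben–Hoesch acylation attacks the free resorcinol ring at its only kind of open position (between OH and OMe), the other ring has no open position left because of the bromines, one acyl group deactivates the ring against a second, and hydrolysis of the ketiminium salt gives the ketone.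

**Step 11**
Reactants: 16 1-[2',6'-bis(benzyloxy)-3',5'-dibromo-2,6-dihydroxy-4,4'-dimethoxybiphenyl-3-yl]ethanone; 17 4-methoxybenzaldehyde
Product: 18 (2E)-1-[2',6'-bis(benzyloxy)-3',5'-dibromo-2,6-dihydroxy-4,4'-dimethoxybiphenyl-3-yl]-3-(4-methoxyphenyl)prop-2-en-1-one
Conditions: 50% aq. KOH, EtOH, rt; then 1 M HCl
Reagents that add atoms: none
Why: Claisen–Schmidt condensation of the methyl ketone with a non-enolisable aldehyde, the E-alkene resulting from dehydration to the conjugated, more stable enone.

**Step 12**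
Reactants: 18 (2E)-1-[2',6'-bis(benzyloxy)-3',5'-dibromo-2,6-dihydroxy-4,4'-dimethoxybiphenyl-3-yl]-3-(4-methoxyphenyl)prop-2-en-1-one
Product: 19 8-[2,6-bis(benzyloxy)-3,5-dibromo-4-methoxyphenyl]-7-hydroxy-5-methoxy-2-(4-methoxyphenyl)-4H-chromen-4-one
Conditions: I2 (10 mol%), DMSO, 120 °C
Reagents that add atoms: none
Why: Iodine-catalysed oxidative cyclisation of a 2'-hydroxychalcone (oxa-Michael addition, then dehydrogenation with DMSO as terminal oxidant) can only use the hydroxyl next to the axis, since the other flank of the carbonyl is the methyl ether, so the 8-aryl flavone results.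

**Step 13**
Reactants: 19 8-[2,6-bis(benzyloxy)-3,5-dibromo-4-methoxyphenyl]-7-hydroxy-5-methoxy-2-(4-methoxyphenyl)-4H-chromen-4-one
Product: 20 8-(2,6-dihydroxy-4-methoxyphenyl)-7-hydroxy-5-methoxy-2-(4-methoxyphenyl)-4H-chromen-4-one
Conditions: H2 (1 atm), Pd/C (10% Pd on carbon), Et3N (2.5 equiv), EtOAc/MeOH, rt
Reagents that add atoms: none
Why: Catalytic hydrogenolysis removes both benzyl ethers and, with Et3N as HBr acceptor, both aryl bromides in one operation, while the pyranone C2=C3 bond, part of a vinylogous ester, should resist reduction at 1 atm.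

**Step 14**
Reactants: 20 8-(2,6-dihydroxy-4-methoxyphenyl)-7-hydroxy-5-methoxy-2-(4-methoxyphenyl)-4H-chromen-4-one
Product: 21 8-(3-acetyl-2,6-dihydroxy-4-methoxyphenyl)-7-hydroxy-5-methoxy-2-(4-methoxyphenyl)-4H-chromen-4-one (racemic about the axis)
Conditions: AcOH, BF3·OEt2, 80 °C; then aq. NaOAc, MeOH
Reagents that add atoms: acetic acid, CC(=O)O
Why: Friedel–Crafts acetylation (O-acetate and Fries-type migration under BF3) should occur on the freed 5-methoxyresorcinol ring, the only electron-rich ring not deactivated by a carbonyl group, at one of its two equivalent positions, and the BF2 chelate of the product blocks a second acylation.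

**Step 15**
Reactants: 21 8-(3-acetyl-2,6-dihydroxy-4-methoxyphenyl)-7-hydroxy-5-methoxy-2-(4-methoxyphenyl)-4H-chromen-4-one; 22 4-(benzyloxy)benzaldehyde
Product: 23 8-{3-[(2E)-3-[4-(benzyloxy)phenyl]prop-2-enoyl]-2,6-dihydroxy-4-methoxyphenyl}-7-hydroxy-5-methoxy-2-(4-methoxyphenyl)-4H-chromen-4-one
Conditions: 50% aq. KOH, EtOH, rt; then 1 M HCl
Reagents that add atoms: none
Why: Claisen–Schmidt condensation as in step 11, with the 7-phenoxide shielding the existing flavone from hydroxide and the E-alkene again set by dehydration to the conjugated enone.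

**Step 16**
Reactants: 23 8-{3-[(2E)-3-[4-(benzyloxy)phenyl]prop-2-enoyl]-2,6-dihydroxy-4-methoxyphenyl}-7-hydroxy-5-methoxy-2-(4-methoxyphenyl)-4H-chromen-4-one
Product: 24 2-[4-(benzyloxy)phenyl]-7-hydroxy-8-[7-hydroxy-5-methoxy-2-(4-methoxyphenyl)-4-oxo-4H-chromen-8-yl]-5-methoxy-4H-chromen-4-one
Conditions: I2 (10 mol%), DMSO, 120 °C
Reagents that add atoms: none
Why: Iodine/DMSO oxidative cyclisation as in step 12, in which only the hydroxyl beside the axis is ortho to the enone carbonyl (the other flank is the methyl ether), so the second pyranone closes to the 8''-linked isomer.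

**Step 17**
Reactants: 24 2-[4-(benzyloxy)phenyl]-7-hydroxy-8-[7-hydroxy-5-methoxy-2-(4-methoxyphenyl)-4-oxo-4H-chromen-8-yl]-5-methoxy-4H-chromen-4-one
Product: 25 5,7-dihydroxy-8-[5,7-dihydroxy-2-(4-methoxyphenyl)-4-oxo-4H-chromen-8-yl]-2-(4-hydroxyphenyl)-4H-chromen-4-one (target, racemic about the axis)
Conditions: BCl3 (excess), C6HMe5, CH2Cl2, −78 °C to rt; then MeOH/H2O
Reagents that add atoms: none
Why: Chelation-controlled Lewis acid dealkylation, in which BCl3 bound to each C4 carbonyl cleaves the peri 5- and 5''-methyl ethers and, with pentamethylbenzene trapping the benzyl cation, the benzyl ether, while the non-chelated 4'-methyl ether is inert to BCl3 at room temperature.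

**Compound list**
1 | 2,4,6-trihydroxybenzaldehyde | O=Cc1c(O)cc(O)cc1O | starting material
2 | 2,6-dihydroxy-4-methoxybenzaldehyde | COc1cc(O)c(C=O)c(O)c1 | intermediate
3 | 2,6-bis(benzyloxy)-4-methoxybenzaldehyde | O=Cc1c(OCc2ccccc2)cc(OC)cc1OCc1ccccc1 | intermediate
4 | 2,6-bis(benzyloxy)-3,5-dibromo-4-methoxybenzaldehyde | O=Cc1c(OCc2ccccc2)c(Br)c(OC)c(Br)c1OCc1ccccc1 | intermediate
5 | 1,3-bis(benzyloxy)-4,6-dibromo-5-methoxy-2-(2-methoxyethenyl)benzene (E/Z mixture) | COC=Cc1c(OCc2ccccc2)c(Br)c(OC)c(Br)c1OCc1ccccc1 | intermediate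
6 | [2,6-bis(benzyloxy)-3,5-dibromo-4-methoxyphenyl]acetaldehyde | O=CCc1c(OCc2ccccc2)c(Br)c(OC)c(Br)c1OCc1ccccc1 | intermediate (not isolated)
7 | [2,6-bis(benzyloxy)-3,5-dibromo-4-methoxyphenyl]acetic acid | OC(=O)Cc1c(OCc2ccccc2)c(Br)c(OC)c(Br)c1OCc1ccccc1 | intermediate
8 | methyl acetoacetate | COC(=O)CC(C)=O | starting material
9 | 1-{[2,6-bis(benzyloxy)-3,5-dibromo-4-methoxyphenyl]acetyl}-1H-imidazole | O=C(Cc1c(OCc2ccccc2)c(Br)c(OC)c(Br)c1OCc1ccccc1)n1ccnc1 | intermediate (not isolated)
10 | methyl 6-[2,6-bis(benzyloxy)-3,5-dibromo-4-methoxyphenyl]-3,5-dioxohexanoate | COC(=O)CC(=O)CC(=O)Cc1c(OCc2ccccc2)c(Br)c(OC)c(Br)c1OCc1ccccc1 | intermediate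
11 | 6-[2,6-bis(benzyloxy)-3,5-dibromo-4-methoxybenzyl]-4-hydroxy-2H-pyran-2-one | O=c1cc(O)cc(Cc2c(OCc3ccccc3)c(Br)c(OC)c(Br)c2OCc2ccccc2)o1 | intermediate
12 | 6-[2,6-bis(benzyloxy)-3,5-dibromo-4-methoxybenzyl]-4-methoxy-2H-pyran-2-one | COc1cc(Cc2c(OCc3ccccc3)c(Br)c(OC)c(Br)c2OCc2ccccc2)oc(=O)c1 | intermediate (key-step precursor)
13 | methyl (2E)-6-[2,6-bis(benzyloxy)-3,5-dibromo-4-methoxyphenyl]-3-methoxy-5-oxohex-2-enoate | COC(=O)/C=C(/OC)CC(=O)Cc1c(OCc2ccccc2)c(Br)c(OC)c(Br)c1OCc1ccccc1 | intermediate (not isolated)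
14 | 2',6'-bis(benzyloxy)-3',5'-dibromo-4,4'-dimethoxybiphenyl-2,6-diol | COc1cc(O)c(-c2c(OCc3ccccc3)c(Br)c(OC)c(Br)c2OCc2ccccc2)c(O)c1 | intermediate (key-step product)
15 | 1-[2',6'-bis(benzyloxy)-3',5'-dibromo-2,6-dihydroxy-4,4'-dimethoxybiphenyl-3-yl]ethan-1-iminium chloride | COc1cc(O)c(-c2c(OCc3ccccc3)c(Br)c(OC)c(Br)c2OCc2ccccc2)c(O)c1C(C)=[NH2+].[Cl-] | intermediate (not isolated)
16 | 1-[2',6'-bis(benzyloxy)-3',5'-dibromo-2,6-dihydroxy-4,4'-dimethoxybiphenyl-3-yl]ethanone | COc1cc(O)c(-c2c(OCc3ccccc3)c(Br)c(OC)c(Br)c2OCc2ccccc2)c(O)c1C(C)=O | intermediate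
17 | 4-methoxybenzaldehyde | COc1ccc(C=O)cc1 | starting material
18 | (2E)-1-[2',6'-bis(benzyloxy)-3',5'-dibromo-2,6-dihydroxy-4,4'-dimethoxybiphenyl-3-yl]-3-(4-methoxyphenyl)prop-2-en-1-one | COc1ccc(/C=C/C(=O)c2c(OC)cc(O)c(-c3c(OCc4ccccc4)c(Br)c(OC)c(Br)c3OCc3ccccc3)c2O)cc1 | intermediate
19 | 8-[2,6-bis(benzyloxy)-3,5-dibromo-4-methoxyphenyl]-7-hydroxy-5-methoxy-2-(4-methoxyphenyl)-4H-chromen-4-one | COc1ccc(-c2cc(=O)c3c(OC)cc(O)c(-c4c(OCc5ccccc5)c(Br)c(OC)c(Br)c4OCc4ccccc4)c3o2)cc1 | intermediate
20 | 8-(2,6-dihydroxy-4-methoxyphenyl)-7-hydroxy-5-methoxy-2-(4-methoxyphenyl)-4H-chromen-4-one | COc1ccc(-c2cc(=O)c3c(OC)cc(O)c(-c4c(O)cc(OC)cc4O)c3o2)cc1 | intermediate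
21 | 8-(3-acetyl-2,6-dihydroxy-4-methoxyphenyl)-7-hydroxy-5-methoxy-2-(4-methoxyphenyl)-4H-chromen-4-one (racemic axis) | COc1ccc(-c2cc(=O)c3c(OC)cc(O)c(-c4c(O)cc(OC)c(C(C)=O)c4O)c3o2)cc1 | intermediate
22 | 4-(benzyloxy)benzaldehyde | O=Cc1ccc(OCc2ccccc2)cc1 | starting material
23 | 8-{3-[(2E)-3-[4-(benzyloxy)phenyl]prop-2-enoyl]-2,6-dihydroxy-4-methoxyphenyl}-7-hydroxy-5-methoxy-2-(4-methoxyphenyl)-4H-chromen-4-one (racemic axis) | COc1ccc(-c2cc(=O)c3c(OC)cc(O)c(-c4c(O)cc(OC)c(C(=O)/C=C/c5ccc(OCc6ccccc6)cc5)c4O)c3o2)cc1 | intermediate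
24 | 2-[4-(benzyloxy)phenyl]-7-hydroxy-8-[7-hydroxy-5-methoxy-2-(4-methoxyphenyl)-4-oxo-4H-chromen-8-yl]-5-methoxy-4H-chromen-4-one (racemic axis) | COc1ccc(-c2cc(=O)c3c(OC)cc(O)c(-c4c(O)cc(OC)c5c(=O)cc(-c6ccc(OCc7ccccc7)cc6)oc45)c3o2)cc1 | intermediate
25 | 5,7-dihydroxy-8-[5,7-dihydroxy-2-(4-methoxyphenyl)-4-oxo-4H-chromen-8-yl]-2-(4-hydroxyphenyl)-4H-chromen-4-one (racemic axis) | COc1ccc(-c2cc(=O)c3c(O)cc(O)c(-c4c(O)cc(O)c5c(=O)cc(-c6ccc(O)cc6)oc45)c3o2)cc1 | target

Total steps: 17. Longest linear sequence: 17 steps (1 to 25; compounds 8, 17 and 22 are bought).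

**Steps most likely to fail**

Step 9. The crowded aryl-bearing enolate may close too slowly, so that the opened chain is cut by methoxide in a retro-Claisen sense or simply relactonises. The fallback sets out from diketo ester 10 and comes back at 14. The unmethylated 3,5-dioxo ester is cyclised as its sodium enolate (NaH, diglyme, heat) in a Dieckmann-type Claisen condensation to 2',6'-bis(benzyloxy)-3',5'-dibromo-4'-methoxybiphenyl-2,4,6-triol F1. The marker methyl group is then introduced by acid-catalysed mono-etherification (dry HCl, MeOH, rt), which should favour the hydroxyl para to the aryl group because the two ortho hydroxyls are shielded by the perpendicular ring.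

Step 6. The dianion may take a proton from the acidic CH2 of the acyl imidazole faster than it attacks the carbonyl, so the acyl donor is lost as its enolate. The fallback sets out from acid 7 and comes back at 10. The acid is converted with (COCl)2 and catalytic DMF into [2,6-bis(benzyloxy)-3,5-dibromo-4-methoxyphenyl]acetyl chloride F2; the fully substituted ring cannot be acylated by the reagent. F2 is then combined without strong base with commercial 1-methoxy-1,3-bis(trimethylsilyloxy)buta-1,3-diene in CH2Cl2 (−78 to 20 °C). This γ-acylation of a bis(silyl enol ether), followed by aqueous HCl, gives 10.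

Step 15. Enolisation of the triply deprotonated ketone may be so slow that hydroxide opens the existing pyranone ring during the long exposure. The fallback sets out from 21 and comes back at 24, passing by chalcone 23 and step 16. Compound 21 is deprotonated with excess LiN(SiMe3)2 (THF, −78 °C) and C-aroylated with 4-(benzyloxy)benzoyl chloride to 1-[4-(benzyloxy)phenyl]-3-{2,4-dihydroxy-3-[7-hydroxy-5-methoxy-2-(4-methoxyphenyl)-4-oxo-4H-chromen-8-yl]-6-methoxyphenyl}propane-1,3-dione F3. This Baker–Venkataraman-type diketone is cyclodehydrated with catalytic p-TsOH in toluene at reflux to give 24 directly.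

**Further compounds**
F1 | step 9 | 2',6'-bis(benzyloxy)-3',5'-dibromo-4'-methoxybiphenyl-2,4,6-triol | Oc1cc(O)c(-c2c(OCc3ccccc3)c(Br)c(OC)c(Br)c2OCc2ccccc2)c(O)c1
F2 | step 6 | [2,6-bis(benzyloxy)-3,5-dibromo-4-methoxyphenyl]acetyl chloride | O=C(Cl)Cc1c(OCc2ccccc2)c(Br)c(OC)c(Br)c1OCc1ccccc1
F3 | step 15 | 1-[4-(benzyloxy)phenyl]-3-{2,4-dihydroxy-3-[7-hydroxy-5-methoxy-2-(4-methoxyphenyl)-4-oxo-4H-chromen-8-yl]-6-methoxyphenyl}propane-1,3-dione | COc1ccc(-c2cc(=O)c3c(OC)cc(O)c(-c4c(O)cc(OC)c(C(=O)CC(=O)c5ccc(OCc6ccccc6)cc5)c4O)c3o2)cc1
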